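**Retrosynthetic overview**

1. Target 23 ⇐ Δ15 triol 21 (singlet-oxygen ene reaction with titanium-mediated oxygen transfer puts in 16-OH and the 14,15-epoxide last) ⇐ ketone 20 (MeLi sets C10).
2. 20 ⇐ seco-precursor 17 in one flask: an epoxonium cascade closes the oxepane, then the cyclohexanone; a silver-triggered cation–olefin closure then forms the cycloheptene on the preformed cyclopentane.
3. 17 ⇐ allylic bromide 11 (C1–C16) + cyclopentyl sulfone 15 (C17–C23), joined by sulfone alkylation and desulfonylation.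
4. 11 ⇐ γ-alkylation of the silyloxyallyl anion of Shi diepoxide 8 (geranyl bromide + C2 + C2) with C5 dibromide 9.
5. 15 ⇐ (S)-linalool: a sulfonyl-radical 5-exo cyclization closes the cyclopentane (C18–C22) first, then dehydration and Mukaiyama hydration reset C19. Ring order: cyclopentane → oxepane → cyclohexane → cycloheptene → epoxide.

Assumption: locants C1–C23 are the squalene-skeleton positions of the target (oxepane O between C2 and C7; C3 CHOH; C6/C7 ring fusion; C10 carbinol; C12–C13 linker; C14/C15 epoxide; C16 CHOH; C18/C22 hydroazulene fusion; C19 carbinol; C23 CMe2).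

**Route**

Step 1
Reactants: 1 geranyl bromide; 2 acetaldehyde N,N-dimethylhydrazone
Product: 4 (4E)-5,9-dimethyldeca-4,8-dienal, via hydrazone 3 (not isolated)
Conditions: LiN(iPr)2, THF, −78 → 0 °C; then 1, −78 °C → rt; then 1 M aq. oxalic acid, Et2O, rt
Reagents that add atoms: water, O
Why: Corey–Enders alkylation, in which the lithiated hydrazone (an azaenolate) displaces the primary allylic bromide by SN2 without touching the E-olefin and mild acid hydrolysis then unmasks the two-carbon-homologated aldehyde, with no stereocenter formed.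

Step 2
Reactants: 4 (4E)-5,9-dimethyldeca-4,8-dienal; 5 vinylmagnesium bromide
Product: 7 tert-butyl{[(6E)-7,11-dimethyldodeca-1,6,10-trien-3-yl]oxy}dimethylsilane, via bromomagnesium alkoxide 6 (not isolated)
Conditions: CH2=CHMgBr, THF, −78 → 0 °C; then t-BuMe2SiCl, imidazole, DMF, rt
Reagents that add atoms: tert-butyldimethylsilyl chloride, CC(C)(C)[Si](C)(C)Cl
Why: Grignard 1,2-addition followed by silylation of the alkoxide gives the secondary allylic silyl ether needed as a ketone homoenolate precursor, and the new carbinol center is left racemic because it becomes sp2 in step 4.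

Step 3
Reactants: 7 trienyl silyl ether
Product: 8 tert-butyl{[(6R,7R,10R)-6,7:10,11-diepoxy-7,11-dimethyldodec-1-en-3-yl]oxy}dimethylsilane (both carbinol epimers)
Conditions: Shi ketone (D-fructose-derived, 0.6 equiv), 2KHSO5·KHSO4·K2SO4 (Oxone), K2CO3, Bu4NHSO4, MeCN/(MeO)2CH2/aq. buffer pH 10.5, 0 °C
Reagents that add atoms: potassium peroxymonosulfate, [K+].[O-]S(=O)(=O)OO
Why: Shi asymmetric epoxidation, in which the dioxirane of the D-fructose-derived ketone attacks only the two trisubstituted olefins (the monosubstituted vinyl group is inert) through the spiro transition state, giving the R epoxide at C3 and the R,R epoxide at C6/C7, which fixes C3 and C7 and, after inversion in step 10, C6.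

Step 4
Reactants: 8 diepoxy allyl silyl ether; 9 (2E)-1,4-dibromo-2-methylbut-2-ene
Product: 11 (2E,6Z,10R,11R,14R)-1-bromo-7-[(tert-butyldimethylsilyl)oxy]-10,11:14,15-diepoxy-2,11,15-trimethylhexadeca-2,6-diene, via α-silyloxyallyllithium 10 (not isolated)
Conditions: s-BuLi (1.1 equiv), THF/HMPA, −78 °C, 10 min; then 9 (3 equiv), −78 °C
Reagents that add atoms: none
Why: Still–Evans homoenolate chemistry, in which the α-silyloxyallyl anion, held in its oxygen-chelated cis form, is alkylated at its γ-carbon by SN2 at the less hindered CH2Br of 9 (the one remote from the methyl group), which forges C12–C13 and gives the Z enol silane at C10–C11 regiospecifically, the short metalation at −78 °C sparing the trisubstituted epoxides.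

Step 5
Reactants: 12 (S)-(+)-linalool
Product: 13 (1S,2R,3R)-3-(2-chloropropan-2-yl)-1-methyl-2-[(4-methylbenzenesulfonyl)methyl]cyclopentan-1-ol (OH, CH2Ts and CMe2Cl all cis; separated from its diastereomers)
Conditions: TsCl (1.2 equiv), [Cu(dap)2]Cl (1 mol %; monovalent copper, dap = 2,9-bis(4-methoxyphenyl)-1,10-phenanthroline), MeCN, 530 nm LED, rt
Reagents that add atoms: 4-methylbenzenesulfonyl chloride, Cc1ccc(cc1)S(Cl)(=O)=O
Why: Atom-transfer radical addition–cyclization (Kharasch type), in which the sulfonyl radical adds to the vinyl terminus, the C18 radical closes 5-exo-trig onto the prenyl olefin through a Beckwith chair that places the CH2Ts and CMe2 groups cis and keeps the small, sulfone-hydrogen-bonded hydroxyl (rather than the methyl) on their side, and chlorine transfer to the tertiary radical ends the chain, so that C18 and C22 are set relative to the linalool carbinol center.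

Step 6
Reactants: 13 cyclopentanol
Product: 14 1-({[(1R,5R)-5-(2-chloropropan-2-yl)-2-methylcyclopent-2-en-1-yl]methyl}sulfonyl)-4-methylbenzene
Conditions: Burgess reagent (MeO2CN(−)SO2N(+)Et3), benzene, 50 °C
Reagents that add atoms: none
Why: Burgess syn-elimination of the tertiary alcohol, in which only the C20 and methyl hydrogens are syn to the hydroxyl (H18 is anti), so the endocyclic olefin forms together with a little exocyclic isomer that converges in step 7, and C19 is erased while C18 and C22 are untouched.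

Step 7
Reactants: 14 cyclopentene
Product: 15 (1R,2R,3R)-3-(2-chloropropan-2-yl)-1-methyl-2-[(4-methylbenzenesulfonyl)methyl]cyclopentan-1-ol (ring methyl, CH2Ts and CMe2Cl cis; OH trans)
Conditions: Co(acac)2 (20 mol %), PhSiH3, O2 (1 atm), i-PrOH, rt
Reagents that add atoms: dioxygen, O=O
Why: Mukaiyama hydration (metal-hydride hydrogen-atom transfer, Markovnikov), in which hydrogen adds to C20 and dioxygen traps the planar tertiary C19 radical on the face opposite the adjacent CH2Ts and the cis CMe2Cl groups, which puts the hydroxyl trans and the methyl cis to them as the target requires.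

Step 8
Reactants: 15 cyclopentyl sulfone; 11 allylic bromide
Product: 16 C17-tosyl seco-precursor (C16–C17 bond formed; mixture of C17 epimers)
Conditions: n-BuLi (2.1 equiv), THF/HMPA, −78 °C; then 11, −78 → −40 °C
Reagents that add atoms: none
Why: Sulfone (Julia-type) alkylation, in which the α-sulfonyl carbanion of the alkoxide–carbanion dianion displaces the primary allylic bromide by SN2, forming C16–C17 without disturbing the enol silane, the epoxides or the tertiary chloride, and the new C17 center is removed in step 9.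

Step 9
Reactants: 16 C17-tosyl seco-precursor
Product: 17 seco-precursor ((3R,6R,7R)-diepoxide, Z C10 silyl enol ether, E Δ14 olefin, (18R,19R,22R)-cyclopentanol with C23 tertiary chloride)
Conditions: Na/Hg (6% Na), Na2HPO4, THF/MeOH, −20 °C
Reagents that add atoms: none
Why: Reductive desulfonylation by single-electron transfer cleaves only the alkyl–SO2Ar bond under phosphate-buffered, cold conditions that the tert-butyldimethylsilyl enol ether, the epoxides and the tertiary chloride survive.

Step 10
Reactants: 17 seco-precursor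
Product: 20 tetracyclic keto diol (C10 ketone, Δ15(16) olefin, 14-H on the face of H18/H22), via bicyclic bis(trimethylsilyl) ether 18 (not isolated), via tetracyclic bis(trimethylsilyl) ether 19 (not isolated)
Conditions: Me3SiOSO2CF3 (3 equiv), 2,6-di-tert-butyl-4-methylpyridine (5 equiv), CH2Cl2, −78 °C; then AgOSO2CF3 (1.5 equiv), −78 → −30 °C; then 1 M HCl, THF, 0 °C
Reagents that add atoms: none
Why: Two cation–olefin cyclizations in one flask, in which silylation of the 2,3-epoxide lets the 6,7-epoxide oxygen open it at C2 (oxepane) and the Z enol silane then opens the resulting epoxonium ion at C6 with inversion through a chair (C3 and C7 retained, C11 side chain equatorial) to give the trans-fused cyclohexanone, after which silver-assisted ionization of the tertiary chloride gives the C23 cation that the Δ14 olefin captures in the Markovnikov 7-endo mode on the cis-substituted cyclopentane (cis ring fusion, C13 chain pseudo-equatorial) and the C15 cation loses the unhindered C16 proton to the pyridine base.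

Step 11
Reactants: 20 tetracyclic keto diol
Product: 21 Δ15 triol (C10 methyl carbinol)
Conditions: MeLi (6 equiv), Et2O/THF, −78 → −20 °C
Reagents that add atoms: methyllithium, [Li]C
Why: 1,2-Addition of methyllithium to the cyclohexanone occurs from the equatorial direction, anti to the axial C6 methyl group that blocks axial approach, giving the axial C10 hydroxyl and equatorial methyl of the target.

Step 12
Reactants: 21 Δ15 triol
Product: 23 CNP0203623.2, via allylic hydroperoxide 22 (not isolated)
Conditions: O2, tetraphenylporphyrin (sensitiser), visible light, Ti(OiPr)4 (20 mol %; tetravalent titanium), 4 Å MS, CH2Cl2, −20 °C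
Reagents that add atoms: dioxygen, O=O
Why: Schenck ene reaction followed by titanium-mediated oxygen transfer, in which singlet oxygen adds to C16 on the convex face (that of H18 and H22) while abstracting the pseudo-axial H14 on the ring-substituted (cis-effect) side of the olefin, and the titanium alkoxide of the resulting allylic hydroperoxide delivers its distal oxygen to the new Δ14 olefin syn to the C16 oxygen, setting C14, C15 and C16.

**Compound list**

1 | geranyl bromide, (2E)-1-bromo-3,7-dimethylocta-2,6-diene | CC(C)=CCC/C(C)=C/CBr | starting material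
2 | acetaldehyde N,N-dimethylhydrazone | CC=NN(C)C | starting material
3 | (4E)-5,9-dimethyldeca-4,8-dienal N,N-dimethylhydrazone | CC(C)=CCC/C(C)=C/CCC=NN(C)C | intermediate
4 | (4E)-5,9-dimethyldeca-4,8-dienal | CC(C)=CCC/C(C)=C/CCC=O | intermediate
5 | vinylmagnesium bromide | C=C[Mg]Br | starting material
6 | bromomagnesium (6E)-7,11-dimethyldodeca-1,6,10-trien-3-olate | CC(C)=CCC/C(C)=C/CCC(O[Mg]Br)C=C | intermediate
7 | tert-butyl{[(6E)-7,11-dimethyldodeca-1,6,10-trien-3-yl]oxy}dimethylsilane (racemic) | CC(C)=CCC/C(C)=C/CCC(O[Si](C)(C)C(C)(C)C)C=C | intermediate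
8 | tert-butyl{[(6R,7R,10R)-6,7:10,11-diepoxy-7,11-dimethyldodec-1-en-3-yl]oxy}dimethylsilane (both carbinol epimers) | CC1(C)O[C@@H]1CC[C@@]1(C)O[C@@H]1CCC(O[Si](C)(C)C(C)(C)C)C=C | intermediate
9 | (2E)-1,4-dibromo-2-methylbut-2-ene | BrC/C=C(\C)CBr | starting material
10 | α-silyloxyallyllithium of 8 (lithiated at the carbinol carbon) | CC1(C)O[C@@H]1CC[C@@]1(C)O[C@@H]1CCC([Li])(O[Si](C)(C)C(C)(C)C)C=C | intermediate
11 | (2E,6Z,10R,11R,14R)-1-bromo-7-[(tert-butyldimethylsilyl)oxy]-10,11:14,15-diepoxy-2,11,15-trimethylhexadeca-2,6-diene | CC1(C)O[C@@H]1CC[C@@]1(C)O[C@@H]1CC/C(O[Si](C)(C)C(C)(C)C)=C/CC/C=C(\C)CBr | intermediate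
12 | (S)-(+)-linalool, (3S)-3,7-dimethylocta-1,6-dien-3-ol | C=C[C@@](C)(O)CCC=C(C)C | starting material
13 | (1S,2R,3R)-3-(2-chloropropan-2-yl)-1-methyl-2-[(4-methylbenzenesulfonyl)methyl]cyclopentan-1-ol | Cc1ccc(cc1)S(=O)(=O)C[C@@H]1[C@@H](CC[C@]1(C)O)C(C)(C)Cl | intermediate
14 | 1-({[(1R,5R)-5-(2-chloropropan-2-yl)-2-methylcyclopent-2-en-1-yl]methyl}sulfonyl)-4-methylbenzene | Cc1ccc(cc1)S(=O)(=O)C[C@@H]1[C@@H](CC=C1C)C(C)(C)Cl | intermediate
15 | (1R,2R,3R)-3-(2-chloropropan-2-yl)-1-methyl-2-[(4-methylbenzenesulfonyl)methyl]cyclopentan-1-ol | Cc1ccc(cc1)S(=O)(=O)C[C@@H]1[C@@H](CC[C@@]1(C)O)C(C)(C)Cl | intermediate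
16 | C17-tosyl seco-precursor (11 joined through C16 to the sulfonyl-bearing carbon of 15; C17 epimers) | CC1(C)O[C@@H]1CC[C@@]1(C)O[C@@H]1CC/C(O[Si](C)(C)C(C)(C)C)=C/CC/C=C(\C)CC(S(=O)(=O)c1ccc(C)cc1)[C@@H]1[C@@H](CC[C@@]1(C)O)C(C)(C)Cl | intermediate
17 | seco-precursor: (3R,6R,7R)-diepoxide, Z C10 tert-butyldimethylsilyl enol ether, E Δ14 olefin, (18R,19R,22R)-cyclopentanol with C23 chloride | CC1(C)O[C@@H]1CC[C@@]1(C)O[C@@H]1CC/C(O[Si](C)(C)C(C)(C)C)=C/CC/C=C(\C)CC[C@@H]1[C@@H](CC[C@@]1(C)O)C(C)(C)Cl | intermediate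
18 | oxepane-fused cyclohexanone with C3 and C19 trimethylsilyl ethers, right half still open (C23 chloride) | CC1(C)O[C@@H]2CCC(=O)[C@H](CC/C=C(\C)CC[C@@H]3[C@@H](CC[C@@]3(C)O[Si](C)(C)C)C(C)(C)Cl)[C@@]2(C)CC[C@H]1O[Si](C)(C)C | intermediate
19 | tetracyclic Δ15 ketone, C3 and C19 trimethylsilyl ethers | CC1(C)O[C@@H]2CCC(=O)[C@H](CC[C@H]3C(C)=CC[C@@H]4[C@@H](CC[C@@]4(C)O[Si](C)(C)C)C3(C)C)[C@@]2(C)CC[C@H]1O[Si](C)(C)C | intermediate
20 | tetracyclic keto diol: C10 ketone, C3 and C19 hydroxyls, Δ15(16) olefin, cis-fused hydroazulene | CC1(C)O[C@@H]2CCC(=O)[C@H](CC[C@H]3C(C)=CC[C@@H]4[C@@H](CC[C@@]4(C)O)C3(C)C)[C@@]2(C)CC[C@H]1O | intermediate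
21 | Δ15 triol: 20 with C10 converted to the axial-OH methyl carbinol (10S) | CC1(C)O[C@@H]2CC[C@](C)(O)[C@H](CC[C@H]3C(C)=CC[C@@H]4[C@@H](CC[C@@]4(C)O)C3(C)C)[C@@]2(C)CC[C@H]1O | intermediate
22 | (16R)-16-hydroperoxide with Δ14(15) olefin | CC1(C)O[C@@H]2CC[C@](C)(O)[C@H](CCC3=C(C)[C@H](OO)C[C@@H]4[C@@H](CC[C@@]4(C)O)C3(C)C)[C@@]2(C)CC[C@H]1O | intermediate
23 | CNP0203623.2 (3R,6R,7R,10S,11R,14S,15R,16R,18R,19R,22R) | CC1(C)O[C@@H]2CC[C@](C)(O)[C@H](CC[C@@]34O[C@]3(C)[C@H](O)C[C@@H]3[C@@H](CC[C@@]3(C)O)C4(C)C)[C@@]2(C)CC[C@H]1O | target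

**Step count and risks**

Total: 12 steps. Longest linear sequence: 9 steps (1, 2, 3, 4, 8, 9, 10, 11, 12); the linalool branch (5, 6, 7) joins at step 8.

Most likely to fail:

Step 10. The silver-triggered 7-endo closure may lose to E1 elimination or to a 1,2-hydride shift from C22, and the silyloxocarbenium ion formed in the first cascade could be intercepted by the Δ14 olefin. Fallback, setting out from 17 and returning at 20: run only the trimethylsilyl triflate stage and, after the acidic work-up, isolate the bicyclic chloro keto diol F5. Dehydrochlorinate it with DBU (toluene, 80 °C) to the isopropenyl compound F6. Then close the seven-membered ring by a hydrogen-atom-transfer-initiated radical–polar crossover cyclization (Co(salen), i.e. Co(C16H14N2O2), divalent cobalt; N-fluoro-2,4,6-trimethylpyridinium triflate; PhSiH3; hexafluoroisopropanol/CH2Cl2, 0 °C). This generates the C23 cation under neutral conditions and only at the 1,1-disubstituted olefin, and gives 20.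

Step 12. The ene reaction may abstract H17 instead of H14, giving the tertiary 15-hydroperoxide. It may also find H14 poorly aligned. Fallback, setting out from 21 and returning at 23: epoxidize the Δ15 olefin from the convex face with dimethyldioxirane (acetone, 0 °C) to the 15,16-epoxide F7. Open it at the tertiary carbon with MgBr2·OEt2 (Et2O, −20 °C, inversion at C15) to the bromohydrin F8. Eliminate HBr with DBU, anti-periplanar to H14, to give the Δ14 allylic alcohol F9. Then carry out the hydroxyl-directed epoxidation with VO(acac)2 (tetravalent vanadium) and t-BuOOH in CH2Cl2, which delivers the epoxide syn to 16-OH and gives 23.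

Step 4. s-BuLi may attack the epoxides, the allyl anion may cyclize onto the C6–C7 epoxide, or alkylation may occur at the α-carbon. Fallback, setting out from 8 and returning at 11: remove the silyl group with Bu4NF to the allylic alcohol F1 and oxidize it with Dess–Martin periodinane to the vinyl ketone F2. Separately, couple 9 with vinylmagnesium bromide 5 (CuI cat., THF, −30 °C, substitution at the less hindered CH2Br) to give (2E)-1-bromo-2-methylhexa-2,5-diene F3. Join F2 and F3 by olefin cross-metathesis with the second-generation Hoveyda–Grubbs catalyst, RuCl2(H2IMes)(=CH–C6H4-2-OiPr), to give the E-enone F4. Install the Z enol silane by copper hydride-catalysed 1,4-hydrosilylation ([(Ph3P)CuH]6, monovalent copper, t-BuMe2SiH, toluene), which gives 11 without any strong base.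

**Further compounds**

F1 | step 4 | (6R,7R,10R)-6,7:10,11-diepoxy-7,11-dimethyldodec-1-en-3-ol | CC1(C)O[C@@H]1CC[C@@]1(C)O[C@@H]1CCC(O)C=C
F2 | step 4 | (6R,7R,10R)-6,7:10,11-diepoxy-7,11-dimethyldodec-1-en-3-one | CC1(C)O[C@@H]1CC[C@@]1(C)O[C@@H]1CCC(=O)C=C
F3 | step 4 | (2E)-1-bromo-2-methylhexa-2,5-diene | C=CC/C=C(\C)CBr
F4 | step 4 | (2E,5E,10R,11R,14R)-1-bromo-10,11:14,15-diepoxy-2,11,15-trimethylhexadeca-2,5-dien-7-one | CC1(C)O[C@@H]1CC[C@@]1(C)O[C@@H]1CCC(=O)/C=C/C/C=C(\C)CBr
F5 | step 10 | bicyclic chloro keto diol (left half cyclized, C3 and C19 hydroxyls free, C23 chloride) | CC1(C)O[C@@H]2CCC(=O)[C@H](CC/C=C(\C)CC[C@@H]3[C@@H](CC[C@@]3(C)O)C(C)(C)Cl)[C@@]2(C)CC[C@H]1O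
F6 | step 10 | isopropenyl analogue of F5 (C23=CH2) | CC1(C)O[C@@H]2CCC(=O)[C@H](CC/C=C(\C)CC[C@@H]3[C@@H](CC[C@@]3(C)O)C(C)=C)[C@@]2(C)CC[C@H]1O
F7 | step 12 | 15,16-epoxide of 21 (oxygen on the face of H18/H22) | CC1(C)O[C@@H]2CC[C@](C)(O)[C@H](CC[C@H]3[C@]4(C)O[C@@H]4C[C@@H]4[C@@H](CC[C@@]4(C)O)C3(C)C)[C@@]2(C)CC[C@H]1O
F8 | step 12 | 15-bromo-16-hydroxy compound (bromine anti to H14) | CC1(C)O[C@@H]2CC[C@](C)(O)[C@H](CC[C@H]3[C@@](C)(Br)[C@H](O)C[C@@H]4[C@@H](CC[C@@]4(C)O)C3(C)C)[C@@]2(C)CC[C@H]1O
F9 | step 12 | Δ14(15) allylic alcohol with (16R)-hydroxyl | CC1(C)O[C@@H]2CC[C@](C)(O)[C@H](CCC3=C(C)[C@H](O)C[C@@H]4[C@@H](CC[C@@]4(C)O)C3(C)C)[C@@]2(C)CC[C@H]1O
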